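All runs stem from a simulated flask from invented constants; the scatter is artificial.

**The limit.** One G holds two units of Q yet enters the count of X as one, so a flask that still holds G cannot show its whole charge as X. The dilute flask is the large term. What concentration takes off is a correction, and the correction is what is reckoned here.

| flask | Q | remark | time |
|---|---|---|---|
| eta | 0.067 M | run made earlier |  |
| theta | 0.98 M | run made earlier |  |
| ash | 0.050 M |  | 3.0 min |
| oak | 0.20 M |  | 3.0 min |
| cedar | 0.80 M |  | 3.0 min |
| maple | 0.30 M |  | 3.0 min |

| run | time / s | X / % |
|---|---|---|
| eta | 10.0 | 12 |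
| eta | 25.0 | 33 |
| eta | 40.0 | 42 |
| eta | 60.0 | 53 |
| eta | 90.0 | 61 |
| theta | 10.0 | 13 |
| theta | 25.0 | 28 |
| theta | 40.0 | 38 |
| theta | 60.0 | 44 |
| theta | 90.0 | 52 |

(each reading ± 1.5 percentage points)

- percent here means Q units held: one G counts as two
- what is said of X includes G
- steps thought possible: Q + X <-> G; J <-> Z; Q -> X; Q <-> J; Q <-> E
- in an amount of X, one G counts as one X

- the flasks by amount of X, in percent of the Q charged, highest first, at 3.0 min (ash / oak / cedar / maple)
- the amount of X, in percent of the Q charged of the flask you put first, at 3.0 min
- the amount of X, in percent of the Q charged of the flask you put last, at 3.0 min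

**The price.** At 90.0 s the eta run shows 61% and the theta run 52%, each reading with a scatter of 1.5 percentage points. That gap over the difference in charge is 0.0986 M⁻¹, the price of concentration: the fraction of the charge missing from the count of X per molar charged.

**The decision.** Cedar holds 16.0 times the molarity of ash, so the same material needs that much less solvent. Taking the price over to 3.0 min, the reckoning here sets cedar's cost against ash at 7.4 points. That is a small correction, so cedar stays in the plan, with the count falling as the charge rises.

**The forecast.** The forecast gives ash > oak > maple > cedar, with 75% (70% to 80%) for ash and 68% (62% to 73%) for cedar, holding that “the lag grows with concentration”. Its gap is 7 points, against 7.4 points reckoned here.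

**The flask.** The order is ash > oak > maple > cedar, with ash at 77.0% and cedar at 65.4%, both inside the forecast's ranges.

    Q + X ⇌ G, settled at all times (K = 6.48 M⁻¹)
    J ⇌ Z (K = 1.20, k = 2.79 min⁻¹)
    Q → X (k = 1.05 min⁻¹)
    Q ⇌ J (K = 0.400, k = 0.259 min⁻¹)
    Q ⇌ E (K = 0.850, k = 0.140 min⁻¹)

**The price used.** Ash and cedar stand 12 points apart, more than the 7.4 points reckoned. For cedar read at 80 s, the eta readings at 60.0 s and 90.0 s interpolate to 58.3%, and the price takes off 7.2 points, leaving 51.1% against the 50.9% that flask gives. Cedar's shortfall at 3.0 min is one of time: it reaches 98.4% at 30.0 min, and run length is the main reason, 95% of what is missing.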